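**Retrosynthetic overview**
The ketone carbon C4 is bonded to the ring carbon next to the phenolic 2-OH of the 2,5-dihydroxyphenyl ring and is 1,4-related to the C1 acid through the stereocentre C2. The strategy rests on this: the C3–C4 bond is cut as the addition of a salicylaldehyde formyl C–H across a 2-alkylacrylate, with the hydrogen delivered to C2.
The acrylate comes from (E)-geranylacetone through its terminal enol triflate and a palladium alkoxycarbonylation (C1 from CO). Geranylacetone comes from geraniol through geranyl bromide and acetoacetate.
The aldehyde is 2,5-dihydroxybenzaldehyde silylated only at the 5-OH. The aryl silyl ether and the silylethyl ester are both removed by fluoride in the last step.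
No ring is formed; the benzene ring is bought. The chain bonds are made in the order geranyl C1–acetoacetate carbon, C2–C1, C3–C4.
Key step: step 7

Assumption: the ligand antipode that gives (S) at C2 in step 7 cannot be assigned on paper; that enantiomer of QuinoxP* is fixed in a pilot run and the route is written for it.

**Route**

Step 1
Reactants: 1 geraniol ((2E)-3,7-dimethylocta-2,6-dien-1-ol)
Product: 2 geranyl bromide ((2E)-1-bromo-3,7-dimethylocta-2,6-diene)
Conditions: PBr3 (0.4 equiv), Et2O, −10 °C
Reagents that add atoms: phosphorus tribromide, BrP(Br)Br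
Why: Bromination of a primary allylic alcohol through its phosphite ester with SN2 displacement by bromide; at low temperature in ether the E alkene should be kept and little tertiary bromide should form.

Step 2
Reactants: 2 geranyl bromide; 3 ethyl acetoacetate (1.3 equiv)
Product: 5 racemic ethyl 2-geranylacetoacetate (ethyl (4E)-2-acetyl-5,9-dimethyldeca-4,8-dienoate), via sodium enolate of ethyl acetoacetate 4 (not isolated)
Conditions: NaH (1.1 equiv), THF, 0 °C; then 2, 0 °C → rt
Reagents that add atoms: none
Why: Acetoacetic ester alkylation, in which the soft enolate 4 should attack the primary allylic bromide at carbon by SN2; the excess of 3 holds back dialkylation, and the new racemic centre disappears in step 3.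

Step 3
Reactants: 5 racemic ethyl 2-geranylacetoacetate
Product: 8 geranylacetone ((5E)-6,10-dimethylundeca-5,9-dien-2-one), via sodium 2-geranylacetoacetate 6 (not isolated), via 2-geranylacetoacetic acid 7 (not isolated)
Conditions: 5% aq NaOH, MeOH, rt; then 1 M HCl to pH 2–3, 40 °C
Reagents that add atoms: none
Why: Ketonic cleavage of an acetoacetic ester: saponification to 6, acidification to the β-keto acid 7 and decarboxylation through the cyclic six-membered transition state; dilute acid at 40 °C should leave the trisubstituted alkenes untouched.

Step 4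
Reactants: 8 geranylacetone
Product: 10 (5E)-6,10-dimethylundeca-1,5,9-trien-2-yl trifluoromethanesulfonate, via lithium terminal enolate of geranylacetone 9 (not isolated)
Conditions: LDA (1.1 equiv), THF, −78 °C (8 added to the base); PhNTf2 (1.05 equiv), −78 → 0 °C; H2O quench
Reagents that add atoms: N-phenylbis(trifluoromethanesulfonimide), O=S(=O)(N(c1ccccc1)S(=O)(=O)C(F)(F)F)C(F)(F)F
Why: Kinetic enolisation of a methyl ketone by LDA should remove the less hindered methyl proton, and O-sulfonylation of enolate 9 fixes the terminal enol triflate.

Step 5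
Reactants: 10 enol triflate; 11 2-(trimethylsilyl)ethanol (5 equiv)
Product: 12 2-(trimethylsilyl)ethyl (5E)-6,10-dimethyl-2-methylideneundeca-5,9-dienoate
Conditions: Pd(OAc)2 (5 mol%), dppf (6 mol%), Et3N (2 equiv), CO (1 atm), DMF, 50 °C
Reagents that add atoms: carbon monoxide, [C-]#[O+]
Why: Palladium-catalysed alkoxycarbonylation of an enol triflate (oxidative addition, CO insertion, alcoholysis of the acyl palladium) installs C1 as the ester; the excess of 11 should make alcoholysis faster than acylpalladation of the C5 alkene.

Step 6
Reactants: 13 2,5-dihydroxybenzaldehyde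
Product: 14 5-(tert-butyldimethylsilyloxy)-2-hydroxybenzaldehyde
Conditions: TBSCl (1.05 equiv), imidazole (2.2 equiv), CH2Cl2/DMF, 0 °C → rt
Reagents that add atoms: tert-butyldimethylsilyl chloride, CC(C)(C)[Si](C)(C)Cl
Why: Selective silylation: the 2-OH is hydrogen-bonded to the formyl oxygen and flanked by it, so one equivalent of silyl chloride should react only at the free 5-OH.

Step 7
Reactants: 12 silylethyl 2-homogeranylacrylate (1.5 equiv); 14 5-(tert-butyldimethylsilyloxy)-2-hydroxybenzaldehyde
Product: 15 2-(trimethylsilyl)ethyl (2S,5E)-2-{2-[5-(tert-butyldimethylsilyloxy)-2-hydroxyphenyl]-2-oxoethyl}-6,10-dimethylundeca-5,9-dienoate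
Conditions: [Rh(cod)Cl]2 (2.5 mol%), QuinoxP* (5.5 mol%), K3PO4 (20 mol%), 1,2-dichloroethane, 50 °C, Ar
Reagents that add atoms: none
Why: Proposed new method: the catalytic base turns the 2-OH of 14 into a rhodium(I) phenoxide, the adjacent formyl C–H adds oxidatively to give a five-membered O,C-chelated acyl rhodium(III) hydride that is slow to lose CO, the acrylate binds through its 1,1-disubstituted alkene, the hydride migrates to the substituted carbon C2, and reductive elimination from the primary alkyl at C3 (held as a five-membered chelate by the ester carbonyl) forms the C3–C4 bond. The closest known reaction types are the rhodium-catalysed enantioselective linear hydroacylation of α-substituted acrylamides to α-stereogenic γ-keto amides and the phenoxide-directed hydroacylation of alkenes by salicylaldehydes; what is untested is the pairing of a salicylaldehyde with a 2-alkylacrylate ester, whose carbonyl binds rhodium less strongly than an amide. No ring is closed and nothing is released, the addition being fully atom-economic. The single new stereocentre C2 is set when the Rh–H adds to one enantiotopic face of the acrylate inside the pocket of the chiral bisphosphine on the rigid acyl–phenoxide chelate, and the ligand antipode is chosen to give (S). Linear regioselectivity is needed and follows because the branched mode would require a tertiary alkyl rhodium and a quaternary carbon; chemoselectivity among three alkenes is needed and follows because the two trisubstituted alkenes neither chelate nor insert readily, so the E alkene is carried through unchanged. The aryl silyl ether and the silylethyl ester should tolerate the weak anhydrous base.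

Step 8
Reactants: 15 protected (S)-γ-keto ester
Product: 17 (2S,5E)-2-[2-(2,5-dihydroxyphenyl)-2-oxoethyl]-6,10-dimethylundeca-5,9-dienoic acid (CNP0303798.1), via hydroquinone silylethyl ester 16 (not isolated)
Conditions: TBAF (1 M in THF, 5 equiv), AcOH (2.5 equiv), degassed THF, 0 °C → rt, Ar; aq citric acid work-up
Reagents that add atoms: none
Why: Fluoride-mediated desilylation: the aryl silyl ether should fall first to give 16, then attack at the trimethylsilyl group fragments the ester to ethylene and the carboxylate; acetic acid keeps the medium from turning strongly basic, argon protects the hydroquinone, and C2, activated only by the ester, should not epimerise.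

**Compound list**
1 | geraniol | CC(C)=CCC/C(C)=C/CO | starting material
2 | geranyl bromide | CC(C)=CCC/C(C)=C/CBr | intermediate
3 | ethyl acetoacetate | CCOC(=O)CC(C)=O | starting material
4 | sodium enolate of ethyl acetoacetate | CCOC(=O)C=C(C)[O-].[Na+] | intermediate (not isolated)
5 | racemic ethyl 2-geranylacetoacetate | CC(C)=CCC/C(C)=C/CC(C(C)=O)C(=O)OCC | intermediate
6 | sodium 2-geranylacetoacetate | CC(C)=CCC/C(C)=C/CC(C(C)=O)C(=O)[O-].[Na+] | intermediate (not isolated)
7 | 2-geranylacetoacetic acid | CC(C)=CCC/C(C)=C/CC(C(C)=O)C(=O)O | intermediate (not isolated)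
8 | (E)-geranylacetone | CC(C)=CCC/C(C)=C/CCC(C)=O | intermediate
9 | lithium terminal enolate of geranylacetone | CC(C)=CCC/C(C)=C/CCC(=C)[O-].[Li+] | intermediate (not isolated)
10 | (5E)-6,10-dimethylundeca-1,5,9-trien-2-yl trifluoromethanesulfonate | CC(C)=CCC/C(C)=C/CCC(=C)OS(=O)(=O)C(F)(F)F | intermediate
11 | 2-(trimethylsilyl)ethanol | C[Si](C)(C)CCO | starting material
12 | 2-(trimethylsilyl)ethyl (5E)-6,10-dimethyl-2-methylideneundeca-5,9-dienoate | CC(C)=CCC/C(C)=C/CCC(=C)C(=O)OCC[Si](C)(C)C | intermediate
13 | 2,5-dihydroxybenzaldehyde | O=Cc1cc(O)ccc1O | starting material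
14 | 5-(tert-butyldimethylsilyloxy)-2-hydroxybenzaldehyde | O=Cc1cc(O[Si](C)(C)C(C)(C)C)ccc1O | intermediate
15 | 2-(trimethylsilyl)ethyl (2S,5E)-2-{2-[5-(tert-butyldimethylsilyloxy)-2-hydroxyphenyl]-2-oxoethyl}-6,10-dimethylundeca-5,9-dienoate | CC(C)=CCC/C(C)=C/CC[C@@H](CC(=O)c1cc(O[Si](C)(C)C(C)(C)C)ccc1O)C(=O)OCC[Si](C)(C)C | intermediate
16 | 2-(trimethylsilyl)ethyl (2S,5E)-2-[2-(2,5-dihydroxyphenyl)-2-oxoethyl]-6,10-dimethylundeca-5,9-dienoate | CC(C)=CCC/C(C)=C/CC[C@@H](CC(=O)c1cc(O)ccc1O)C(=O)OCC[Si](C)(C)C | intermediate (not isolated)
17 | (2S,5E)-2-[2-(2,5-dihydroxyphenyl)-2-oxoethyl]-6,10-dimethylundeca-5,9-dienoic acid | CC(C)=CCC/C(C)=C/CC[C@@H](CC(=O)c1cc(O)ccc1O)C(=O)O | target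

**Step count**
Total: 8 steps. Longest linear sequence: 7 steps (steps 1, 2, 3, 4, 5, 7, 8, from geraniol 1 to target 17).

**Steps most likely to fail**

Step 7 (labelled step). Reversible Rh–H insertion in the unproductive sense may move the acrylate double bond into the chain. The ester may also bind too weakly for turnover, so that decarbonylation of the aldehyde takes over, or face selection at C2 may be low. The fallback uses known chemistry, the NHC-catalysed enantioselective intermolecular Stetter addition of aromatic aldehydes to 2-alkylacrylates, in which the α-centre is set by enantioselective protonation of the ester enolate. It sets out from aldehyde 14. The 2-OH is silylated (TBSOTf, 2,6-lutidine, CH2Cl2, 0 °C) to 2,5-bis(tert-butyldimethylsilyloxy)benzaldehyde F1, because a free phenol would be deprotonated by the Stetter base. F1 and acrylate 12 are then joined with a chiral N-aryl triazolium precatalyst and catalytic Cs2CO3 in toluene at 0 °C to rt; the Breslow intermediate adds to the CH2 terminus, and the catalyst enantiomer is chosen for (S). This should give 2-(trimethylsilyl)ethyl (2S,5E)-2-{2-[2,5-bis(tert-butyldimethylsilyloxy)phenyl]-2-oxoethyl}-6,10-dimethylundeca-5,9-dienoate F2. The fluoride conditions of step 8, with fluoride and acetic acid raised for the extra silyl ether, remove both aryl silyl ethers and the silylethyl ester. The fallback comes back to the route at target 17.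

Step 8. Cleavage of the silylethyl ester may stall under buffered fluoride while the liberated hydroquinone oxidises, or the medium may become basic enough to erode C2. The fallback changes the ester so that the acid is unmasked without fluoride or base. It sets out from triflate 10. Carbonylation as in step 5 but in methanol should give methyl (5E)-6,10-dimethyl-2-methylideneundeca-5,9-dienoate F6. Hydroacylation with 14 under the conditions of step 7 should give methyl (2S,5E)-2-{2-[5-(tert-butyldimethylsilyloxy)-2-hydroxyphenyl]-2-oxoethyl}-6,10-dimethylundeca-5,9-dienoate F7. Trimethyltin hydroxide (1,2-dichloroethane, 70 °C, KHSO4 work-up), a near-neutral ester hydrolysis that spares α-stereocentres, should give (2S,5E)-2-{2-[5-(tert-butyldimethylsilyloxy)-2-hydroxyphenyl]-2-oxoethyl}-6,10-dimethylundeca-5,9-dienoic acid F8. HF·pyridine (THF/pyridine, 0 °C), an acidic fluoride source under which the hydroquinone should not autoxidise, then removes the aryl silyl ether. The fallback comes back at target 17.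

Step 4. Proton transfer may equilibrate the kinetic methyl enolate to the internal one, giving loss of regiocontrol, or the terminal triflate may eliminate. The fallback replaces the vinyl electrophile plus CO by a vinyl anion plus CO2. It sets out from ketone 8. Condensation with 2,4,6-triisopropylbenzenesulfonyl hydrazide (THF, rt) should give geranylacetone 2,4,6-triisopropylbenzenesulfonylhydrazone F3. Treatment with n-BuLi (2.2 equiv, THF/TMEDA, −78 → 0 °C) deprotonates N–H and then the methyl group, and loss of sulfinate and nitrogen (Shapiro reaction) leaves (5E)-6,10-dimethylundeca-1,5,9-trien-2-yllithium F4. Carboxylation with dry CO2 and acidic work-up should give (5E)-6,10-dimethyl-2-methylideneundeca-5,9-dienoic acid F5. Steglich esterification of F5 with alcohol 11 (EDC·HCl, DMAP, CH2Cl2) comes back to the route at acrylate 12, so that steps 4 and 5 are both bypassed.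

**Further compounds**
F1 | step 7 | 2,5-bis(tert-butyldimethylsilyloxy)benzaldehyde | O=Cc1cc(O[Si](C)(C)C(C)(C)C)ccc1O[Si](C)(C)C(C)(C)C
F2 | step 7 | 2-(trimethylsilyl)ethyl (2S,5E)-2-{2-[2,5-bis(tert-butyldimethylsilyloxy)phenyl]-2-oxoethyl}-6,10-dimethylundeca-5,9-dienoate | CC(C)=CCC/C(C)=C/CC[C@@H](CC(=O)c1cc(O[Si](C)(C)C(C)(C)C)ccc1O[Si](C)(C)C(C)(C)C)C(=O)OCC[Si](C)(C)C
F3 | step 4 | geranylacetone 2,4,6-triisopropylbenzenesulfonylhydrazone | CC(C)=CCC/C(C)=C/CCC(C)=NNS(=O)(=O)c1c(C(C)C)cc(C(C)C)cc1C(C)C
F4 | step 4 | (5E)-6,10-dimethylundeca-1,5,9-trien-2-yllithium | CC(C)=CCC/C(C)=C/CCC(=C)[Li]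
F5 | step 4 | (5E)-6,10-dimethyl-2-methylideneundeca-5,9-dienoic acid | CC(C)=CCC/C(C)=C/CCC(=C)C(=O)O
F6 | step 8 | methyl (5E)-6,10-dimethyl-2-methylideneundeca-5,9-dienoate | CC(C)=CCC/C(C)=C/CCC(=C)C(=O)OC
F7 | step 8 | methyl (2S,5E)-2-{2-[5-(tert-butyldimethylsilyloxy)-2-hydroxyphenyl]-2-oxoethyl}-6,10-dimethylundeca-5,9-dienoate | CC(C)=CCC/C(C)=C/CC[C@@H](CC(=O)c1cc(O[Si](C)(C)C(C)(C)C)ccc1O)C(=O)OC
F8 | step 8 | (2S,5E)-2-{2-[5-(tert-butyldimethylsilyloxy)-2-hydroxyphenyl]-2-oxoethyl}-6,10-dimethylundeca-5,9-dienoic acid | CC(C)=CCC/C(C)=C/CC[C@@H](CC(=O)c1cc(O[Si](C)(C)C(C)(C)C)ccc1O)C(=O)O
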